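**Near twin.** The gamma run looks nearly the same as this flask: same substrate and capture agent, but partner at 0.30 M where this flask has 0.400 M.

| setting | alpha | gamma | theta | flask |
|---|---|---|---|---|
| substrate | 0.50 M | 0.50 M | 1 M | 0.50 M |
| partner | 0.20 M | 0.30 M | 0.40 M | 0.400 M |
| capture agent | 0.050 M | 0.050 M | 0.050 M | 0.0500 M |
| remark | run made earlier | run made earlier | run made earlier |  |
| time |  |  |  | 40 min |

| run | time / min | substrate / % | mono adduct / % |
|---|---|---|---|
| alpha | 2.00 | 97 | 0 |
| alpha | 6.00 | 84 | 5 |
| alpha | 12.0 | 80 | 6 |
| alpha | 15.0 | 71 | 4 |
| alpha | 25.0 | 64 | 11 |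
| gamma | 2.00 | 95 | 1 |
| gamma | 4.00 | 92 | 3 |
| gamma | 6.00 | 85 | 2 |
| gamma | 12.0 | 74 | 9 |
| gamma | 25.0 | 63 | 11 |
| theta | 2.00 | 95 | 2 |
| theta | 6.00 | 82 | 4 |
| theta | 12.0 | 68 | 9 |
| theta | 15.0 | 60 | 7 |
| theta | 25.0 | 50 | 13 |

(scatter of a reading: 2 percentage points)



- the substrate standing at 40 min, as a percentage of the substrate charged
- the mono adduct standing at 40 min, as a percentage of the substrate charged
- the bis adduct standing at 40 min, as a percentage of the substrate charged
- the triple product standing at 40 min, as a percentage of the substrate charged

**Reading the split.** At 25.0 min, alpha holds 64% substrate and gamma 63%, though gamma has more partner, so I suppose that substrate also leaves by a route without partner. Dividing the rate of the partner route by that of the other removes time. I let mono adduct stand for the partner side and call R the charge ratio, partner over substrate. My selectivity factor S is then mono adduct standing over substrate lost beyond it, divided by R. The last readings give 1.10, 0.705 and 0.878, with all their scatter, so I take S as 0.895.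

**Two ends.** Mono adduct's share of the lost substrate is then φ = SR/(1+SR). Gamma gets 34.9% and this flask 41.7%. My φ for this flask stands higher than gamma's because its R is larger.

**The forecast.** It gives 50% substrate, 13% mono adduct, 25% bis adduct and 12% triple product, and says of the last two: “The runs do not measure that split directly, so it is a guess.” On its substrate figure, my φ puts 20.9% of the charge in mono adduct, where the forecast has 13%.

**The flask.** It holds 47.6% substrate, 15.8% mono adduct, 1.23% bis adduct and 0.00809% triple product.

    substrate + partner → mono adduct + released group (k = 4.79 × 10⁻⁴ M⁻¹ s⁻¹)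
    partner + mono adduct → bis adduct + released group (k = 1.94 × 10⁻⁴ M⁻¹ s⁻¹)
    partner + bis adduct → triple product + released group (k = 2.78 × 10⁻⁵ M⁻¹ s⁻¹)
    2 substrate → homo dimer (k = 2.71 × 10⁻⁴ M⁻¹ s⁻¹)
    mono adduct + capture agent → trapped intermediate (k = 0.00450 M⁻¹ s⁻¹)
    partner + released group ⇌ idle adduct, settled at all times (K = 51.8 M⁻¹)

In this flask mono adduct makes up 30.2% of the substrate lost, against my φ of 41.7%; the homo dimer holds 30.9% of the charge. Mono adduct in this flask stands at 15.8%, and a run with partner kept from depleting gives 21.9%. This flask's partner is down to 46% of its charge, and that depletion, together with trapping by capture agent, is part of the reason mono adduct stands no higher.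

**Further flask.** For a neighbour flask with 1.6 M partner, S gives φ = 74.1%. The computed neighbour has mono adduct at 50.0% of its lost substrate, with 39.6% of the charge standing as mono adduct.

All runs come from a simulation with made-up constants; noise was put on by code.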